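## Retrosynthetic overview

1. Last disconnection: the ester C–O bond between the halves, giving acid 28 (ring A) and spiro-epoxide 16 (rings B and C); carboxylate attack on the epoxide CH2 makes the ester and frees the tertiary alcohol in one event.
2. Ring A (the cyclohexene) is closed last, by a catalytic enantioselective Diels–Alder reaction of the open-chain trienoate 24 with methyl vinyl ketone; the acetyl group is a temporary activating group that is afterwards turned into isopropyl (methylenation, hydrogenation).
3. Enabling feature: in ring A the C(CH2OH)=CH double bond lies between the CH2–CH2 pair and the CH(arm)–CH(i-Pr) pair; the arm and isopropyl are cis (endo), and the CH2OH-bearing sp2 carbon is 1,4 while the arm-bearing carbon is 1,2 to the isopropyl carbon, so the "para" and "ortho" preferences of a 2-(oxymethyl)-1-alkenylbutadiene coincide; the E-acrylate arm rides in on the diene.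
4. Rings B and C: ring B from (S)-cryptone 5 (organocatalytic Michael addition/aldol condensation of isovaleraldehyde and methyl vinyl ketone); an allene [2+2] photocycloaddition sets the two cis one-carbon arms anti to isopropyl as a temporary cyclobutane, which two ozonolyses unravel; ring C by esterification and ring-closing metathesis.
5. Order of ring formation: ring B (step 2), temporary cyclobutane (step 3, opened in step 7), temporary oxirane (step 4, opened in step 18), ring C (step 10), ring A (step 14).

Key step: step 14

Remark on the chemistry: the sense of induction of the two chiral catalysts (steps 1 and 14) is assigned from the usual shielding models and by analogy with acrylate/butadiene cycloadditions; both catalysts are available as either enantiomer. PMB = 4-methoxybenzyl.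

## Route

Step 1
Reactants: 1 3-methylbutanal (isovaleraldehyde); 2 but-3-en-2-one (methyl vinyl ketone)
Product: 3 (S)-5-oxo-2-(propan-2-yl)hexanal
Conditions: (S)-2-[methoxy(diphenyl)methyl]pyrrolidine (5 mol%), ethyl 3,4-dihydroxybenzoate (20 mol%), neat, 4 °C
Reagents that add atoms: none
Why: Enamine-catalysed Michael addition of an aldehyde to an enone, in which the diphenylmethyl group of the catalyst shields one face of the E-enamine so that the enone should add to give the S-configured α-carbon (the future isopropyl-bearing carbon of ring B).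

Step 2
Reactants: 3 (S)-5-oxo-2-(propan-2-yl)hexanal
Product: 5 (S)-4-(propan-2-yl)cyclohex-2-en-1-one, via hydroxy ketone 4 (not isolated)
Conditions: LiOH, i-PrOH, rt
Reagents that add atoms: none
Why: Intramolecular aldol condensation (methyl-ketone enolate onto the aldehyde, then E1cB loss of water) closes ring B; mild base and short contact should let cyclisation outpace enolisation of the stereocentre, which is no longer α to a carbonyl in the product.

Step 3
Reactants: 5 (S)-4-(propan-2-yl)cyclohex-2-en-1-one; 6 propa-1,2-diene (allene)
Product: 7 (1R,5S,6S)-8-methylidene-5-(propan-2-yl)bicyclo[4.2.0]octan-2-one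
Conditions: hν (medium-pressure Hg lamp, Pyrex filter), 6 in excess, THF, −78 °C; then basic Al2O3
Reagents that add atoms: none
Why: Enone–allene [2+2] photocycloaddition should give the head-to-head adduct (methylidene carbon on the α-carbon) as the cis-fused cyclobutane on the face anti to the neighbouring isopropyl group, so both future arms are set cis to each other and trans to isopropyl; alumina should funnel any trans-fused isomer to cis through the enol.

Step 4
Reactants: 7 (1R,5S,6S)-8-methylidene-5-(propan-2-yl)bicyclo[4.2.0]octan-2-one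
Product: 8 8-methylidene-5-(propan-2-yl)spiro[bicyclo[4.2.0]octane-2,2'-oxirane] (oxirane CH2 on the isopropyl face, oxirane O on the cyclobutane face)
Conditions: Me3S+ I−, KN(SiMe3)2, THF, −10 → 0 °C
Reagents that add atoms: trimethylsulfonium iodide C[S+](C)C.[I-]
Why: Corey–Chaykovsky epoxidation, in which the small sulfonium ylide should attack the ketone axially from the face opposite the axial cyclobutane bond on the α-carbon, placing CH2 on the isopropyl face and oxygen on the face of the future lactone carbonyl (the tertiary-alcohol configuration).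

Step 5
Reactants: 8 spiro-epoxide
Product: 9 5-(propan-2-yl)spiro[bicyclo[4.2.0]octane-2,2'-oxiran]-8-one
Conditions: O3, CH2Cl2/MeOH, NaHCO3, −78 °C; then Me2S
Reagents that add atoms: ozone [O-][O+]=O
Why: Ozonolysis of the exocyclic 1,1-disubstituted alkene with reductive work-up should give the cyclobutanone, the epoxide being inert to ozone under buffered conditions.

Step 6
Reactants: 9 cyclobutanone
Product: 10 8-(trimethylsilyloxy)-5-(propan-2-yl)spiro[bicyclo[4.2.0]oct-7-ene-2,2'-oxirane]
Conditions: LiN(i-Pr)2, Me3SiCl (internal quench), THF, −78 °C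
Reagents that add atoms: chlorotrimethylsilane C[Si](C)(C)Cl
Why: Kinetic enolate silylation should occur only at the cyclobutanone CH2, because enolisation toward the ring-fusion carbon would create a highly strained ring-fusion cyclobutene (which also keeps the β-epoxide from E1cB opening).

Step 7
Reactants: 10 silyl enol ether
Product: 12 5-formyl-6-(propan-2-yl)-1-oxaspiro[2.5]octane-4-carboxylic acid (formyl and carboxyl cis), via trimethylsilyl ester 11 (not isolated)
Conditions: O3, CH2Cl2, −78 °C; then Me2S; pH 7 aqueous work-up
Reagents that add atoms: ozone [O-][O+]=O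
Why: Ozonolysis of the silyl enol ether cleaves the former C(=O)–CH2 bond of the cyclobutanone into a silyl ester and an aldehyde, so the temporary four-membered ring is unravelled into two cis one-carbon arms of different oxidation level with no stereocentre touched.

Step 8
Reactants: 12 aldehyde acid
Product: 13 5-ethenyl-6-(propan-2-yl)-1-oxaspiro[2.5]octane-4-carboxylic acid
Conditions: Ph3P+CH3 Br−, KN(SiMe3)2, THF, 0 °C; add 12 at −78 °C, then 0 °C; NaH2PO4 work-up
Reagents that add atoms: methyltriphenylphosphonium bromide C[P+](c1ccccc1)(c1ccccc1)c1ccccc1.[Br-]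
Why: Wittig methylenation of the aldehyde (or its cyclic hydroxy-lactone form) with the acid masked in situ as its carboxylate, which suppresses enolisation next to the carboxyl group; low temperature guards the formyl-bearing carbon, already in its equatorial configuration.

Step 9
Reactants: 13 vinyl acid; 14 tert-butyl 2-(bromomethyl)prop-2-enoate
Product: 15 2-(tert-butoxycarbonyl)prop-2-en-1-yl 5-ethenyl-6-(propan-2-yl)-1-oxaspiro[2.5]octane-4-carboxylate
Conditions: K2CO3, DMF, 0 °C → rt
Reagents that add atoms: none
Why: O-Alkylation of the carboxylate by the allylic bromide (SN2 or SN2', both leading to the same ester) under conditions too mild to open the epoxide.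

Step 10
Reactants: 15 diene ester
Product: 16 tert-butyl 1-oxo-6-(propan-2-yl)-3,5a,6,7,8,9a-hexahydro-1H-spiro[2-benzoxepine-9,2'-oxirane]-4-carboxylate (cis ring fusion)
Conditions: second-generation Grubbs catalyst RuCl2(=CHPh)(PCy3)(H2IMes) (5 mol%), toluene (2 mM), 80 °C
Reagents that add atoms: none
Why: Ring-closing metathesis between the vinyl group and the 1,1-disubstituted acrylate closes the seven-membered lactone (ring C) with loss of ethylene; the cis arms preorganise closure and the ring enforces the required alkene geometry.

Step 11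
Reactants: 17 2,3-dibromoprop-1-ene; 18 (4-methoxyphenyl)methanol
Product: 19 1-{[(2-bromoprop-2-en-1-yl)oxy]methyl}-4-methoxybenzene
Conditions: NaH, THF, 0 °C → rt
Reagents that add atoms: none
Why: Williamson ether synthesis at the allylic bromide, the vinylic bromide being inert to the alkoxide.

Step 12
Reactants: 18 (4-methoxyphenyl)methanol; 20 methyl 2-(dimethoxyphosphoryl)prop-2-enoate; 21 prop-2-enal
Product: 23 methyl (2E)-2-{[(4-methoxyphenyl)methoxy]methyl}penta-2,4-dienoate, via phosphonate carbanion 22 (not isolated)
Conditions: NaH, THF, 0 °C; 20, −78 °C; then 21, −78 → 0 °C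
Reagents that add atoms: none
Why: Tandem oxa-Michael addition/Horner–Wadsworth–Emmons olefination, in which the alkoxide adds to the phosphonoacrylate and the resulting α-branched stabilised carbanion olefinates the aldehyde, which should give mainly the E isomer (ester trans to vinyl) as with 2-phosphonopropionates.

Step 13
Reactants: 19 2-bromoallyl PMB ether; 23 dienoate
Product: 24 methyl (2E,4E)-2,6-bis{[(4-methoxyphenyl)methoxy]methyl}hepta-2,4,6-trienoate
Conditions: Pd(OAc)2 (5 mol%), K2CO3, n-Bu4NCl, DMF, 40 °C
Reagents that add atoms: none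
Why: Heck reaction, in which the alkenylpalladium bromide inserts the terminal CH2= of the dienoate and syn β-hydride elimination restores conjugation to give the new E double bond.

Step 14
Reactants: 24 trienoate; 2 but-3-en-2-one (methyl vinyl ketone)
Product: 25 methyl (2E)-3-[(1S,6S)-6-acetyl-3-{[(4-methoxyphenyl)methoxy]methyl}cyclohex-2-en-1-yl]-2-{[(4-methoxyphenyl)methoxy]methyl}prop-2-enoate (acetyl and arm cis)
Conditions: (R)-3,3-diphenyl-1-(2-methylphenyl)tetrahydro-1H,3H-pyrrolo[1,2-c][1,3,2]oxazaborole (20 mol%) activated with (CF3SO2)2NH, CH2Cl2, −78 → −40 °C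
Reagents that add atoms: none
Why: The protonated oxazaborolidine binds the s-cis enone and lowers its LUMO, and a concerted, asynchronous [4π+2π] cycloaddition joins the unsubstituted diene terminus of 24 to the β-carbon of 2 and the alkenyl-bearing terminus to its α-carbon; the closest known reaction type is the cationic-oxazaborolidine-catalysed Diels–Alder reaction of acyclic enones with 1- and 2-substituted butadienes. Ring A is closed by intermolecular suprafacial cycloaddition (two C–C bonds at once), and the ring double bond arises between the two inner diene carbons, exactly where the alkoxymethyl group sits. The acetyl-bearing and arm-bearing carbons should become cis through the endo transition state combined with the E geometry of the reacting diene double bond, and their absolute configuration is set by the catalyst, whose aryl groups shield one face of the bound enone. Regioselectivity is needed and is secured twice over, because the "ortho" preference of the 1-alkenyl group and the "para" preference of the 2-alkoxymethyl group point to the same adduct. Site selectivity is secured because the inner diene would have to react through its fully substituted ester-bearing terminus, and the E-acrylate is carried through unchanged, so the arm-bearing carbon is never an epimerisable aldehyde α-centre.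

Step 15
Reactants: 25 methyl ketone
Product: 26 methyl (2E)-3-[(1S,6S)-3-{[(4-methoxyphenyl)methoxy]methyl}-6-(prop-1-en-2-yl)cyclohex-2-en-1-yl]-2-{[(4-methoxyphenyl)methoxy]methyl}prop-2-enoate
Conditions: Zn, CH2Br2, TiCl4, THF/CH2Cl2, 0 °C → rt
Reagents that add atoms: dibromomethane BrCBr
Why: Takai–Lombardo methylenation, whose non-basic gem-dimetallic reagent should convert the methyl ketone into the isopropenyl group without epimerising the adjacent cis stereocentre and without touching the ester.

Step 16
Reactants: 26 isopropenyl compound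
Product: 27 methyl (2E)-3-[(1S,6R)-3-{[(4-methoxyphenyl)methoxy]methyl}-6-(propan-2-yl)cyclohex-2-en-1-yl]-2-{[(4-methoxyphenyl)methoxy]methyl}prop-2-enoate
Conditions: H2 (1 atm), RhCl(PPh3)3 (5 mol%), benzene, rt
Reagents that add atoms: none
Why: Homogeneous hydrogenation with RhCl(PPh3)3 should reduce the 1,1-disubstituted isopropenyl alkene far faster than the two trisubstituted alkenes (one of them conjugated), and no stereocentre is formed.

Step 17
Reactants: 27 methyl ester
Product: 28 (2E)-3-[(1S,6R)-3-{[(4-methoxyphenyl)methoxy]methyl}-6-(propan-2-yl)cyclohex-2-en-1-yl]-2-{[(4-methoxyphenyl)methoxy]methyl}prop-2-enoic acid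
Conditions: LiOH, THF/MeOH/H2O, 40 °C; then dilute HCl to pH 4
Reagents that add atoms: lithium hydroxide [Li+].[OH-]
Why: Saponification of the methyl ester, with no stereocentre α to the carbonyl and PMB ethers stable to base.

Step 18
Reactants: 28 acid (1.2 equiv); 16 spiro-epoxide lactone
Product: 29 protected target (2 PMB ethers, tert-butyl ester)
Conditions: Cs2CO3 (0.2 equiv), DMF, 60 °C
Reagents that add atoms: none
Why: Carboxylate opening of the 2,2-disubstituted epoxide by SN2 attack at the CH2 terminus, which leaves the C–O bond of the quaternary carbon untouched, so the ester link is formed and the tertiary alcohol is revealed with its configuration in the same event (the alkoxide is reprotonated by further acid, so base is catalytic).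

Step 19
Reactants: 29 protected target
Product: 30 CNP0361406.7 (target)
Conditions: CF3CO2H/CH2Cl2 (1:4), anisole, 0 °C; NaHCO3 work-up
Reagents that add atoms: none
Why: Acidolysis, in which both PMB ethers and the tert-butyl ester ionise to stabilised cations that are trapped by anisole or lost as isobutene, while the deactivated tertiary alcohol, the lactone and the ester link should survive.

## Compound list

1 | 3-methylbutanal (isovaleraldehyde) | CC(C)CC=O | starting material
2 | but-3-en-2-one (methyl vinyl ketone) | CC(=O)C=C | starting material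
3 | (S)-5-oxo-2-(propan-2-yl)hexanal | CC(=O)CC[C@@H](C(C)C)C=O | intermediate
4 | (4S)-3-hydroxy-4-(propan-2-yl)cyclohexan-1-one (both carbinol epimers) | O=C1CC[C@@H](C(C)C)C(O)C1 | intermediate (not isolated)
5 | (S)-4-(propan-2-yl)cyclohex-2-en-1-one ((S)-cryptone) | O=C1CC[C@@H](C(C)C)C=C1 | intermediate
6 | propa-1,2-diene (allene) | C=C=C | starting material
7 | (1R,5S,6S)-8-methylidene-5-(propan-2-yl)bicyclo[4.2.0]octan-2-one (cis-fused, cyclobutane anti to isopropyl) | O=C1CC[C@@H](C(C)C)[C@@H]2CC(=C)[C@@H]21 | intermediate
8 | 8-methylidene-5-(propan-2-yl)spiro[bicyclo[4.2.0]octane-2,2'-oxirane] (oxirane CH2 cis to isopropyl, oxirane O cis to cyclobutane) | O1C[C@]12CC[C@@H](C(C)C)[C@@H]3CC(=C)[C@@H]32 | intermediate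
9 | 5-(propan-2-yl)spiro[bicyclo[4.2.0]octane-2,2'-oxiran]-8-one (configuration as 8) | O1C[C@]12CC[C@@H](C(C)C)[C@@H]3CC(=O)[C@@H]32 | intermediate
10 | 8-(trimethylsilyloxy)-5-(propan-2-yl)spiro[bicyclo[4.2.0]oct-7-ene-2,2'-oxirane] (configuration as 8) | O1C[C@]12CC[C@@H](C(C)C)[C@@H]3C=C(O[Si](C)(C)C)[C@@H]32 | intermediate
11 | trimethylsilyl 5-formyl-6-(propan-2-yl)-1-oxaspiro[2.5]octane-4-carboxylate (configuration as 12) | O1C[C@]12CC[C@@H](C(C)C)[C@H](C=O)[C@@H]2C(=O)O[Si](C)(C)C | intermediate (not isolated)
12 | 5-formyl-6-(propan-2-yl)-1-oxaspiro[2.5]octane-4-carboxylic acid (formyl and carboxyl cis, both trans to isopropyl; oxirane O cis to carboxyl) | O1C[C@]12CC[C@@H](C(C)C)[C@H](C=O)[C@@H]2C(=O)O | intermediate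
13 | 5-ethenyl-6-(propan-2-yl)-1-oxaspiro[2.5]octane-4-carboxylic acid (configuration as 12) | O1C[C@]12CC[C@@H](C(C)C)[C@H](C=C)[C@@H]2C(=O)O | intermediate
14 | tert-butyl 2-(bromomethyl)prop-2-enoate | C=C(CBr)C(=O)OC(C)(C)C | starting material
15 | 2-(tert-butoxycarbonyl)prop-2-en-1-yl 5-ethenyl-6-(propan-2-yl)-1-oxaspiro[2.5]octane-4-carboxylate (configuration as 12) | O1C[C@]12CC[C@@H](C(C)C)[C@H](C=C)[C@@H]2C(=O)OCC(=C)C(=O)OC(C)(C)C | intermediate
16 | tert-butyl 1-oxo-6-(propan-2-yl)-3,5a,6,7,8,9a-hexahydro-1H-spiro[2-benzoxepine-9,2'-oxirane]-4-carboxylate (cis ring fusion; isopropyl trans to the neighbouring ring-fusion alkenyl bond; oxirane O cis to lactone carbonyl) | O1C[C@]12CC[C@@H](C(C)C)[C@@H]3C=C(C(=O)OC(C)(C)C)COC(=O)[C@@H]32 | intermediate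
17 | 2,3-dibromoprop-1-ene | C=C(Br)CBr | starting material
18 | (4-methoxyphenyl)methanol | COc1ccc(CO)cc1 | starting material
19 | 1-{[(2-bromoprop-2-en-1-yl)oxy]methyl}-4-methoxybenzene | C=C(Br)COCc1ccc(OC)cc1 | intermediate
20 | methyl 2-(dimethoxyphosphoryl)prop-2-enoate | COC(=O)C(=C)P(=O)(OC)OC | starting material
21 | prop-2-enal (acrolein) | C=CC=O | starting material
22 | methyl 2-(dimethoxyphosphoryl)-3-[(4-methoxyphenyl)methoxy]propanoate, present as its sodium carbanion | COC(=O)C(COCc1ccc(OC)cc1)P(=O)(OC)OC | intermediate (not isolated)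
23 | methyl (2E)-2-{[(4-methoxyphenyl)methoxy]methyl}penta-2,4-dienoate | C=C/C=C(\COCc1ccc(OC)cc1)C(=O)OC | intermediate
24 | methyl (2E,4E)-2,6-bis{[(4-methoxyphenyl)methoxy]methyl}hepta-2,4,6-trienoate | C=C(COCc1ccc(OC)cc1)/C=C/C=C(\COCc1ccc(OC)cc1)C(=O)OC | intermediate
25 | methyl (2E)-3-[(1S,6S)-6-acetyl-3-(PMB-oxymethyl)cyclohex-2-en-1-yl]-2-(PMB-oxymethyl)prop-2-enoate (1,6-cis) | CC(=O)[C@H]1CCC(COCc2ccc(OC)cc2)=C[C@H]1/C=C(\COCc1ccc(OC)cc1)C(=O)OC | intermediate
26 | methyl (2E)-3-[(1S,6S)-3-(PMB-oxymethyl)-6-(prop-1-en-2-yl)cyclohex-2-en-1-yl]-2-(PMB-oxymethyl)prop-2-enoate (1,6-cis) | CC(=C)[C@H]1CCC(COCc2ccc(OC)cc2)=C[C@H]1/C=C(\COCc1ccc(OC)cc1)C(=O)OC | intermediate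
27 | methyl (2E)-3-[(1S,6R)-3-(PMB-oxymethyl)-6-(propan-2-yl)cyclohex-2-en-1-yl]-2-(PMB-oxymethyl)prop-2-enoate (1,6-cis) | CC(C)[C@H]1CCC(COCc2ccc(OC)cc2)=C[C@H]1/C=C(\COCc1ccc(OC)cc1)C(=O)OC | intermediate
28 | (2E)-3-[(1S,6R)-3-(PMB-oxymethyl)-6-(propan-2-yl)cyclohex-2-en-1-yl]-2-(PMB-oxymethyl)prop-2-enoic acid | CC(C)[C@H]1CCC(COCc2ccc(OC)cc2)=C[C@H]1/C=C(\COCc1ccc(OC)cc1)C(=O)O | intermediate
29 | protected target: ester of 28 with the primary hydroxyl of the diol derived from 16 (tertiary OH free, 2 PMB ethers, tert-butyl ester) | CC(C)[C@H]1CCC(COCc2ccc(OC)cc2)=C[C@H]1/C=C(\COCc1ccc(OC)cc1)C(=O)OC[C@@]1(O)CC[C@@H](C(C)C)[C@@H]2C=C(C(=O)OC(C)(C)C)COC(=O)[C@@H]21 | intermediate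
30 | CNP0361406.7 | CC(C)[C@H]1CCC(CO)=C[C@H]1/C=C(\CO)C(=O)OC[C@@]1(O)CC[C@@H](C(C)C)[C@@H]2C=C(C(=O)O)COC(=O)[C@@H]21 | target

## Step count and risks

Total step count: 19. Longest linear sequence: 12 steps (steps 1–10, then 18 and 19).

Steps most likely to fail:

Step 14 (key cycloaddition). The cycloaddition may be too slow because the trienoate is electron-poor and its ester and ether oxygens can sequester the boron catalyst, and enantiofacial control may erode if the temperature has to be raised. The fallback sets out from 24 and uses a bidentate, much more reactive dienophile. Cycloaddition of 24 with 3-acryloyl-1,3-oxazolidin-2-one is catalysed by the divalent copper complex Cu(SbF6)2/(S,S)-2,2'-isopropylidenebis(4-tert-butyl-2-oxazoline) in CH2Cl2 and should give the endo N-acyloxazolidinone F1. Transamidation with MeONHMe·HCl/AlMe3 at −20 °C should give the N-methoxy-N-methylamide F2, and MeMgBr at −78 → −40 °C converts F2 into the methyl ketone; the fallback comes back to the route at 25.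

Step 13 (Heck coupling). The alkenylpalladium intermediate may lose alkoxide by β-elimination, and the triene may oligomerise under the coupling conditions. The fallback sets out from 19 and builds the triene in the other order. Stille coupling of 19 with (E)-3-(tributylstannyl)prop-2-enal (Pd(PPh3)4, CuI, DMF, rt) should give (2E)-4-{[(4-methoxyphenyl)methoxy]methyl}penta-2,4-dienal F3. F3 is then olefinated in the manner of step 12 (18, NaH, 20, through carbanion 22); the fallback comes back to the route at 24.

Step 18 (fragment union). Substitution at the neopentyl-type epoxide CH2 by the hindered carboxylate may be slow, leaving time for base-induced degradation of the lactone on prolonged heating. The fallback sets out from 16 and separates the two events. Cesium formate (HCO2Cs, DMF, 60 °C), a small oxygen nucleophile, opens the epoxide at CH2 to give the hydroxy formate F4. Mild methanolysis (KHCO3, MeOH, 0 °C) gives the diol F5. Yamaguchi esterification of the primary hydroxyl of F5 with 28 (2,4,6-trichlorobenzoyl chloride, Et3N, then 4-(dimethylamino)pyridine) makes the fragment union an acylation; the fallback comes back to the route at 29.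

Further compounds
F1 | step 14 | 3-{[(1S,6S)-configured 2-[(E)-acrylate arm]-4-(PMB-oxymethyl)cyclohex-3-en-1-yl]carbonyl}-1,3-oxazolidin-2-one (arm and acyl cis) | O=C(N2CCOC2=O)[C@H]1CCC(COCc2ccc(OC)cc2)=C[C@H]1/C=C(\COCc1ccc(OC)cc1)C(=O)OC
F2 | step 14 | N-methoxy-N-methylamide corresponding to F1 | CON(C)C(=O)[C@H]1CCC(COCc2ccc(OC)cc2)=C[C@H]1/C=C(\COCc1ccc(OC)cc1)C(=O)OC
F3 | step 13 | (2E)-4-{[(4-methoxyphenyl)methoxy]methyl}penta-2,4-dienal | C=C(COCc1ccc(OC)cc1)/C=C/C=O
F4 | step 18 | hydroxy formate from 16 (primary formate, tertiary OH) | O=COC[C@@]1(O)CC[C@@H](C(C)C)[C@@H]2C=C(C(=O)OC(C)(C)C)COC(=O)[C@@H]21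
F5 | step 18 | diol from 16 (primary and tertiary OH) | OC[C@@]1(O)CC[C@@H](C(C)C)[C@@H]2C=C(C(=O)OC(C)(C)C)COC(=O)[C@@H]21
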